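## Retrosynthetic overview

1. The free C15 alcohol comes from an enal-selective 1,2-reduction of the 3β-acetoxy-15,19-dial. The dial comes from the 3β,15,19-triol by oxidation of both primary alcohols and then acetylation.
2. The triol comes from one hydride reduction of a 3-oxo-15,19-diester. This step sets C3 and releases the auxiliary. The C13=C14 bond comes from a Horner–Wadsworth–Emmons reaction on a C13 methyl ketone.
3. Rings A and B form together in one oxidative radical bicyclisation of an acyclic dienyl β-keto ester. C4–C5 closes ring A, C9–C10 closes ring B, and the terminating oxidation gives C8=C17.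
4. A chiral 8-phenylmenthyl ester fixes the absolute sense. The side chain is kept as a saturated ketone, so no third alkene can carry the cascade on to a third ring.
5. The acyclic ester comes from γ-alkylation (C1–C2 bond) of a 2-methylacetoacetate dianion with an ω-bromide. The bromide is made from (E)-geranylacetone by ketalisation, allylic oxidation and an Appel reaction.

Assumption: (E)-geranylacetone and (−)-8-phenylmenthol are bought as single isomers, and the (1R,2S,5R) auxiliary leaves open the face of the C4 radical that gives the 4R (normal labdane) series drawn here; if the sense proved opposite, the commercial (+)-auxiliary would be used with no other change.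

## Route

Step 1
Reactants: 1 (5E)-6,10-dimethylundeca-5,9-dien-2-one ((E)-geranylacetone)
Product: 2 2-[(3E)-4,8-dimethylnona-3,7-dien-1-yl]-2-methyl-1,3-dioxolane
Conditions: HOCH2CH2OH, p-toluenesulfonic acid (cat.), toluene, reflux, Dean–Stark
Reagents that add atoms: ethylene glycol, OCCO
Why: Acid-catalysed ketalisation masks the methyl ketone against the strongly basic dianion of step 5, makes no stereocentre and leaves the E alkene untouched.

Step 2
Reactants: 2 2-[(3E)-4,8-dimethylnona-3,7-dien-1-yl]-2-methyl-1,3-dioxolane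
Product: 3 (2E,6E)-2,6-dimethyl-9-(2-methyl-1,3-dioxolan-2-yl)nona-2,6-dien-1-ol
Conditions: SeO2 (0.1 equiv), t-BuOOH (2 equiv), CH2Cl2, 0 °C to rt
Reagents that add atoms: tert-butyl hydroperoxide, CC(C)(C)OO (its oxygen atom is relayed through the catalytic SeO2, O=[Se]=O)
Why: Sharpless–Umbreit allylic oxidation (ene reaction then [2,3]-shift) attacks the terminal gem-dimethyl alkene fastest and oxidises only the methyl group trans to the chain, which sets the second E alkene.

Step 3
Reactants: 3 (2E,6E)-2,6-dimethyl-9-(2-methyl-1,3-dioxolan-2-yl)nona-2,6-dien-1-ol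
Product: 4 2-[(3E,7E)-9-bromo-4,8-dimethylnona-3,7-dien-1-yl]-2-methyl-1,3-dioxolane
Conditions: CBr4, PPh3, CH2Cl2, 0 °C
Reagents that add atoms: carbon tetrabromide, BrC(Br)(Br)Br
Why: The Appel reaction turns the primary allylic alcohol into the bromide under neutral conditions, without allylic transposition, loss of alkene geometry or ketal cleavage.

Step 4
Reactants: 5 ethyl 2-methyl-3-oxobutanoate; 6 (1R,2S,5R)-5-methyl-2-(2-phenylpropan-2-yl)cyclohexan-1-ol ((−)-8-phenylmenthol)
Product: 7 (−)-8-phenylmenthyl 2-methyl-3-oxobutanoate (both C2 epimers)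
Conditions: 4-(dimethylamino)pyridine (0.3 equiv), toluene, reflux, ethanol distilled off
Reagents that add atoms: none
Why: Amine-catalysed transesterification of an enolisable β-keto ester (through the acylketene) loads hindered secondary alcohols cleanly, and the epimeric C2 centre is erased later at the radical stage.

Step 5
Reactants: 7 (−)-8-phenylmenthyl 2-methyl-3-oxobutanoate; 4 2-[(3E,7E)-9-bromo-4,8-dimethylnona-3,7-dien-1-yl]-2-methyl-1,3-dioxolane
Product: 10 (−)-8-phenylmenthyl (6E,10E)-2,6,10-trimethyl-3,14-dioxopentadeca-6,10-dienoate, via dilithium dianion 8 (not isolated), via ketal keto ester 9 (not isolated)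
Conditions: lithium diisopropylamide (2.2 equiv), THF, −78 to 0 °C; then 4, 0 °C; then 1 M HCl, THF, rt
Reagents that add atoms: water, O
Why: Huckin–Weiler dianion alkylation joins the more reactive γ-carbon to the allylic bromide by SN2 (C1–C2 bond) with both E alkenes kept, and the acidic work-up hydrolyses the dioxolane.

Step 6
Reactants: 10 (−)-8-phenylmenthyl (6E,10E)-2,6,10-trimethyl-3,14-dioxopentadeca-6,10-dienoate
Product: 11 (−)-8-phenylmenthyl (4R,5R,9S,10R)-3,13-dioxo-14,15-dinorlabd-8(17)-en-19-oate
Conditions: Mn(OAc)3·2H2O (2.2 equiv), Cu(OAc)2·H2O (1.0 equiv), degassed AcOH (0.05 M), rt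
Reagents that add atoms: none
Why: In this Snider-type oxidative free-radical polyene cyclisation trivalent manganese makes the electrophilic C4 radical, two 6-endo closures through a chair–chair array of the two E alkenes give the trans-decalin with axial 4β-ester, 5α-H, axial 10β-methyl and equatorial C9 chain, the stacked phenyl ring of the auxiliary blocks one radical face and fixes the absolute sense (about 6–10:1, minor isomer removed on silica), divalent copper converts the tertiary C8 radical into the less substituted exocyclic alkene by oxidative elimination, and the saturated keto chain stops the cascade after ring B.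

Step 7
Reactants: 11 (−)-8-phenylmenthyl (4R,5R,9S,10R)-3,13-dioxo-14,15-dinorlabd-8(17)-en-19-oate
Product: 12 19-[(−)-8-phenylmenthyl] 15-ethyl (13E)-3-oxolabda-8(17),13-diene-15,19-dioate
Conditions: (EtO)2P(O)CH2CO2Et (3 equiv), NaH (2.8 equiv), THF, 0 to 40 °C; E and Z esters separated on silica
Reagents that add atoms: triethyl phosphonoacetate, CCOC(=O)CP(=O)(OCC)OCC
Why: Horner–Wadsworth–Emmons olefination takes place only at the unhindered methyl ketone (the C3 ketone sits next to quaternary C4) and gives mainly the E enoate, about 5:1 as is usual for 14,15-dinorlabdan-13-ones.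

Step 8
Reactants: 12 19-[(−)-8-phenylmenthyl] 15-ethyl (13E)-3-oxolabda-8(17),13-diene-15,19-dioate
Product: 13 (13E)-labda-8(17),13-diene-3β,15,19-triol
Conditions: LiAlH4 (5 equiv), Et2O/THF, 0 °C to reflux; aqueous work-up
Reagents that add atoms: none
Why: In this hydride reduction the C3 ketone is attacked axially from the α face because the axial C19 ester and the C10 methyl block the β face, which gives the equatorial 3β (3S) alcohol, and the resulting 3-alkoxyaluminate helps reduce the neighbouring hindered ester while the enoate gives the allylic alcohol and the auxiliary is recovered.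

Step 9
Reactants: 13 (13E)-labda-8(17),13-diene-3β,15,19-triol
Product: 14 (13E)-3β-hydroxylabda-8(17),13-diene-15,19-dial
Conditions: TEMPO (2,2,6,6-tetramethylpiperidin-1-oxyl, 0.2 equiv), PhI(OAc)2 (2.5 equiv), CH2Cl2, rt
Reagents that add atoms: none
Why: The nitroxyl/PhI(OAc)2 (Piancatelli–Margarita) oxidation takes primary alcohols far faster than a hindered secondary one, so C15 and C19 become aldehydes, the 3β-alcohol survives and the E enal does not isomerise.

Step 10
Reactants: 14 (13E)-3β-hydroxylabda-8(17),13-diene-15,19-dial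
Product: 15 (13E)-3β-acetoxylabda-8(17),13-diene-15,19-dial
Conditions: Ac2O, pyridine, rt, 24 h (no nucleophilic catalyst)
Reagents that add atoms: acetic anhydride, CC(=O)OC(C)=O
Why: Plain pyridine acetylation is enough for an equatorial 3β-alcohol next to a quaternary carbon (as with triterpenoid 3β-ols), cannot epimerise the non-enolisable C4, and avoids the conjugate addition–elimination that could scramble the enal geometry.

Step 11
Reactants: 15 (13E)-3β-acetoxylabda-8(17),13-diene-15,19-dial
Product: 16 (3S,4R,5R,9S,10R,13E)-3-acetoxy-15-hydroxylabda-8(17),13-dien-19-al (CNP0185120.1)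
Conditions: NaBH4 (0.4 equiv), CeCl3·7H2O (1 equiv), MeOH, −78 °C
Reagents that add atoms: none
Why: Luche reduction gives clean 1,2-reduction of the unhindered enal, while the C19 aldehyde (neopentyl, axial, 1,3-diaxial to the C10 methyl and next to the acetate) and the acetate do not react at this temperature with less than one equivalent of hydride.

## Compound list

| No. | Name | SMILES | Role |
|---|---|---|---|
| 1 | (E)-geranylacetone | CC(=O)CC/C=C(\C)CCC=C(C)C | starting material |
| 2 | 2-[(3E)-4,8-dimethylnona-3,7-dien-1-yl]-2-methyl-1,3-dioxolane | CC1(CC/C=C(\C)CCC=C(C)C)OCCO1 | intermediate |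
| 3 | (2E,6E)-2,6-dimethyl-9-(2-methyl-1,3-dioxolan-2-yl)nona-2,6-dien-1-ol | CC1(CC/C=C(\C)CC/C=C(\C)CO)OCCO1 | intermediate |
| 4 | 2-[(3E,7E)-9-bromo-4,8-dimethylnona-3,7-dien-1-yl]-2-methyl-1,3-dioxolane | CC1(CC/C=C(\C)CC/C=C(\C)CBr)OCCO1 | intermediate |
| 5 | ethyl 2-methyl-3-oxobutanoate | CCOC(=O)C(C)C(C)=O | starting material |
| 6 | (−)-8-phenylmenthol, (1R,2S,5R) | C[C@@H]1CC[C@@H](C(C)(C)c2ccccc2)[C@H](O)C1 | starting material |
| 7 | (−)-8-phenylmenthyl 2-methyl-3-oxobutanoate (C2 epimers) | CC(=O)C(C)C(=O)O[C@@H]1C[C@H](C)CC[C@H]1C(C)(C)c1ccccc1 | intermediate |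
| 8 | dilithium dianion of 7 | [Li+].[Li+].C=C([O-])C(C)=C([O-])O[C@@H]1C[C@H](C)CC[C@H]1C(C)(C)c1ccccc1 | intermediate |
| 9 | (−)-8-phenylmenthyl (6E,10E)-2,6,10-trimethyl-13-(2-methyl-1,3-dioxolan-2-yl)-3-oxotrideca-6,10-dienoate | CC(C(=O)CC/C(C)=C/CC/C(C)=C/CCC1(C)OCCO1)C(=O)O[C@@H]1C[C@H](C)CC[C@H]1C(C)(C)c1ccccc1 | intermediate |
| 10 | (−)-8-phenylmenthyl (6E,10E)-2,6,10-trimethyl-3,14-dioxopentadeca-6,10-dienoate | CC(C(=O)CC/C(C)=C/CC/C(C)=C/CCC(C)=O)C(=O)O[C@@H]1C[C@H](C)CC[C@H]1C(C)(C)c1ccccc1 | intermediate |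
| 11 | (−)-8-phenylmenthyl (4R,5R,9S,10R)-3,13-dioxo-14,15-dinorlabd-8(17)-en-19-oate (4β-axial ester; 5α-H; 9α-H; 10β-methyl) | C=C1CC[C@H]2[C@@](C)(C(=O)O[C@@H]3C[C@H](C)CC[C@H]3C(C)(C)c3ccccc3)C(=O)CC[C@]2(C)[C@H]1CCC(C)=O | intermediate |
| 12 | 19-[(−)-8-phenylmenthyl] 15-ethyl (13E)-3-oxolabda-8(17),13-diene-15,19-dioate | C=C1CC[C@H]2[C@@](C)(C(=O)O[C@@H]3C[C@H](C)CC[C@H]3C(C)(C)c3ccccc3)C(=O)CC[C@]2(C)[C@H]1CC/C(C)=C/C(=O)OCC | intermediate |
| 13 | (13E)-labda-8(17),13-diene-3β,15,19-triol | C=C1CC[C@H]2[C@@](C)(CO)[C@@H](O)CC[C@]2(C)[C@H]1CC/C(C)=C/CO | intermediate |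
| 14 | (13E)-3β-hydroxylabda-8(17),13-diene-15,19-dial | C=C1CC[C@H]2[C@@](C)(C=O)[C@@H](O)CC[C@]2(C)[C@H]1CC/C(C)=C/C=O | intermediate |
| 15 | (13E)-3β-acetoxylabda-8(17),13-diene-15,19-dial | C=C1CC[C@H]2[C@@](C)(C=O)[C@@H](OC(C)=O)CC[C@]2(C)[C@H]1CC/C(C)=C/C=O | intermediate |
| 16 | (3S,4R,5R,9S,10R,13E)-3-acetoxy-15-hydroxylabda-8(17),13-dien-19-al | C=C1CC[C@H]2[C@@](C)(C=O)[C@@H](OC(C)=O)CC[C@]2(C)[C@H]1CC/C(C)=C/CO | target |

## Step count and risks

- Total step count: 11.
- Longest linear sequence: 10 steps (steps 1–3 and 5–11, from 1 to 16). Step 4 is a one-step side branch.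

**Step 6 (bicyclisation).**
- Risks are a modest yield, endocyclic alkene isomers, capture of a C8 cation by the ketone oxygen, and limited facial control.
- The fallback sets out from 10 and comes back at 11. It separates ring formation from alkene formation.
- Compound 10 is deprotonated at its most acidic site with NaH and quenched with PhSeCl. This gives the α-phenylselanyl keto ester F1.
- Irradiation in benzene (sunlamp) generates the same C4 radical. It closes both rings, and the chain is carried by phenylselanyl transfer to C8, giving the tertiary C8 selenide F2.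
- H2O2 with pyridine then makes the selenoxide. Its syn elimination goes towards the unhindered methyl group and gives 11.

**Step 7 (alkene geometry).**
- The risk is an E:Z ratio too low to be useful, or an inseparable mixture.
- The fallback sets out from 11 and comes back at 13. It sets the geometry by carbometalation instead of carbonyl olefination.
- Both ketones of 11 are enolised with lithium diisopropylamide at −78 °C. One equivalent of ClP(O)(OEt)2 is taken up only by the unhindered terminal enolate, giving the enol phosphate F3, while the hindered ring enolate acts as its own protection.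
- More lithium diisopropylamide eliminates phosphate to give the terminal alkyne keto ester F4.
- LiAlH4 gives the alkyne diol F5.
- Negishi methylalumination (Me3Al, Cp2ZrCl2, syn addition, above 98% E) followed by n-BuLi and paraformaldehyde gives 13.

**Step 11 (aldehyde against aldehyde).**
- The risk is partial reduction of C19.
- The fallback sets out from 13 and comes back at 16. It replaces redox chemoselectivity by protection.
- One equivalent of TBSCl with imidazole silylates only the unhindered allylic alcohol, giving the 15-silyl ether F6.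
- TEMPO with PhI(OAc)2 gives the 19-aldehyde F7.
- Ac2O with pyridine and 4-(dimethylamino)pyridine gives the acetate F8.
- Tetrabutylammonium fluoride buffered with AcOH gives 16.

## Further compounds

F1 | step 6 | (−)-8-phenylmenthyl (6E,10E)-2,6,10-trimethyl-3,14-dioxo-2-(phenylselanyl)pentadeca-6,10-dienoate (C2 epimers) | CC([Se]c1ccccc1)(C(=O)CC/C(C)=C/CC/C(C)=C/CCC(C)=O)C(=O)O[C@@H]1C[C@H](C)CC[C@H]1C(C)(C)c1ccccc1
F2 | step 6 | (−)-8-phenylmenthyl 3,13-dioxo-8-(phenylselanyl)-14,15-dinorlabdan-19-oate (C8 epimers) | CC1([Se]c2ccccc2)CC[C@H]2[C@@](C)(C(=O)O[C@@H]3C[C@H](C)CC[C@H]3C(C)(C)c3ccccc3)C(=O)CC[C@]2(C)[C@H]1CCC(C)=O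
F3 | step 7 | (−)-8-phenylmenthyl 13-(diethoxyphosphoryloxy)-3-oxo-14,15-dinorlabda-8(17),13(16)-dien-19-oate | C=C1CC[C@H]2[C@@](C)(C(=O)O[C@@H]3C[C@H](C)CC[C@H]3C(C)(C)c3ccccc3)C(=O)CC[C@]2(C)[C@H]1CCC(=C)OP(=O)(OCC)OCC
F4 | step 7 | (−)-8-phenylmenthyl 3-oxo-15,16-dinorlabd-8(17)-en-13-yn-19-oate | C=C1CC[C@H]2[C@@](C)(C(=O)O[C@@H]3C[C@H](C)CC[C@H]3C(C)(C)c3ccccc3)C(=O)CC[C@]2(C)[C@H]1CCC#C
F5 | step 7 | 15,16-dinorlabd-8(17)-en-13-yne-3β,19-diol | C=C1CC[C@H]2[C@@](C)(CO)[C@@H](O)CC[C@]2(C)[C@H]1CCC#C
F6 | step 11 | (13E)-15-(tert-butyldimethylsilyloxy)labda-8(17),13-diene-3β,19-diol | C=C1CC[C@H]2[C@@](C)(CO)[C@@H](O)CC[C@]2(C)[C@H]1CC/C(C)=C/CO[Si](C)(C)C(C)(C)C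
F7 | step 11 | (13E)-15-(tert-butyldimethylsilyloxy)-3β-hydroxylabda-8(17),13-dien-19-al | C=C1CC[C@H]2[C@@](C)(C=O)[C@@H](O)CC[C@]2(C)[C@H]1CC/C(C)=C/CO[Si](C)(C)C(C)(C)C
F8 | step 11 | (13E)-3β-acetoxy-15-(tert-butyldimethylsilyloxy)labda-8(17),13-dien-19-al | C=C1CC[C@H]2[C@@](C)(C=O)[C@@H](OC(C)=O)CC[C@]2(C)[C@H]1CC/C(C)=C/CO[Si](C)(C)C(C)(C)C
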